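(The data were generated by integration from invented constants.)

At 1.5 h I stood before the elm flask and had to say what it held and which option to take.

| setting | elm | cedar | flask |
|---|---|---|---|
| starting material | 0.050 M | 0.050 M | 0.050 M |
| reagent | 1.3 equiv | 2 equiv | 1.30 equiv |
| temperature | 60 °C | 66 °C | 60 °C |
| remark | the very flask that is asked about, followed so far | run made earlier |  |
| time |  |  | 1.5 h |

- elm (time / min: target / %): 8.00: 61.9; 12.0: 61.6; 20.0: 61.5; 30.0: 61.5; 50.0: 61.4; 90.0: 61.3
- cedar (time / min: target / %): 0.333: 62.7; 1.00: 61.2; 2.00: 59.2; 2.50: 58.8; 4.00: 58.3; 5.00: 59.1

(readings scatter by 0.5 percentage points)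

- south-east: at 1.5 h add reagent, 50.0 % of the amount charged, then wait 1.5 h
- west: change nothing and wait 1.5 h more
- south-west: at 1.5 h raise the temperature by 10 K, then wait 1.5 h
- north-west: at 1.5 h add starting material, 50.0 % of the amount charged, then wait 1.5 h

- additions leave the volume as it is
- the numbers in the tables scatter by 0.5 percentage points (one standard deviation)
- a reading or a percentage of target counts all its forms, free or not

- target, in percent of the starting material first charged, at 1.5 h
- the option that brings most further target ("none" if no option brings more than 2 percentage points) (south-east / west / south-west / north-west / none)
- target present, in percent of the starting material first charged, after south-west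
- target present, in percent of the starting material first charged, after north-west

I read the elm table first, down its column. Target went from 61.9 % at 8.00 min to 61.3 % at 90.0 min, a drift of 0.6 percentage points against a scatter of 0.5 points, so I committed to 61.3 % for now. That left 38.7 % of the charge not shown as target, and I called this part of the charge the missing share.

Then I read the cedar table against it. Cedar read 62.7 % at 0.333 min, long before the first elm reading, and its readings fell by 4.4 points by 4.00 min, about 8.80 times the scatter. Its missing share thus grew from 37.3 % to 41.7 % within minutes, so in cedar target itself was passing into something unseen. The readings did not tell me whether that passage could run back. I therefore did not write off the elm missing share, since the 2 points an option needed was less than that share, but I could not choose an option from it.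

The forecast gave 61.4 %, best option none, 60.3 % after south-west and 61.1 % after north-west, on the ground that “more reagent can only harm, fresh starting material finds no reagent, waiting does nothing”.

The flask gave 61.7 %. The best option was south-west, which brought 7.6 points and left 69.2 %, while north-west left 43.8 %.

    starting material + reagent → target (k = 2.40 L mol⁻¹ s⁻¹, Ea = 62.0 kJ mol⁻¹)
    starting material + 2 reagent → side product A (k = 13.0 L² mol⁻² s⁻¹, Ea = 47.0 kJ mol⁻¹)
    crystals ⇌ target, rate k3*(cs3 - [target]) while solid is left; crystals form when [target] > cs3 (solubility = 1.90 mM, k = 0.780 s⁻¹)
    target ⇌ isomer of the product (K = 5.10, k = 0.0420 s⁻¹, Ea = 89.0 kJ mol⁻¹, ΔH = −47.0 kJ mol⁻¹)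
    starting material + target → side product B (k = 0.400 L mol⁻¹ s⁻¹, Ea = 69.0 kJ mol⁻¹)
    (constants at 60 °C)

The missing share, 38.7 % as I had read it from one scattered reading, was 38.3 % in the flask at 1.5 h, where side product A stood at 15.5 %, isomer of the product at 19.4 % and side product B at 3.49 %. Starting material, the limiting reagent, stood at 0 %, with reagent at 13 % of its own charge. The neighbouring flask, charged with 3.20 equiv of reagent and read at the same time, gave 39.7 % target, so its missing share was 60.3 %, larger than in the flask by 22 points. There the isomer of the product stood at 19.4 %, level with the flask, side product B at 1.06 %, and side product A at 39.8 %.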